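**Retrosynthetic overview**
1. The target comes from global desilylation of a TIPS/TBS-protected tetracycle. Its dihydropyran ring (formed last) is closed by acid-catalysed cyclodehydration of a δ-hydroxy ketone, the tertiary OH adding to the C10 ketone, so both C–O stereocentres are carried in unchanged.
2. That ketone comes from conjugate reduction of an 11-alkylidene ketone, itself from dehydration of an aldol adduct. The key C–C bond (C11 to side-chain C1′) is made by intermolecular aldol addition of the lithium enolate of a 2-prenyl-3,7-bis(silyloxy)dibenzo[b,f]oxepin-10(11H)-one to a (2R,3S)-2,3-bis(silyloxy) aldehyde.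
3. The aldehyde comes from nerol: Sharpless epoxidation with L-(+)-diethyl tartrate, invertive hydrolysis at the tertiary carbon to the (2S,3S)-triol, then hydroxyl differentiation and oxidation.
4. The oxepinone comes from Stille prenylation of an aryl bromide. Its seven-membered ring (formed first) is closed by intramolecular Friedel–Crafts acylation of a 2-aryloxyphenylacetic acid, made by Willgerodt–Kindler reaction of an SNAr-derived diaryl ether acetophenone.
5. Ring order: both benzene rings are bought, the oxepinone ring is formed first, the dihydropyran ring last.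

Assumption: the tricycle is numbered as dibenzo[b,f]oxepine (O5; C10 on the ring B side, C11 on the ring A side) and the pyran ring as O1/C2/C3/C4; read this way the target is (2S,3S), with the 3-OH cis to the 4-methylpent-3-enyl group and trans to the 2-methyl.

Abbreviations: TBS = tert-butyldimethylsilyl, TIPS = triisopropylsilyl, TMS = trimethylsilyl.

**Fragment 1: the oxepinone**

Step 1
Reactants: 1 2-bromo-5-fluoroanisole
Product: 2 1-(5-bromo-2-fluoro-4-methoxyphenyl)ethan-1-one
Conditions: AcCl, AlCl3, CH2Cl2, 0 °C → rt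
Reagents that add atoms: acetyl chloride, CC(=O)Cl
Why: Friedel–Crafts acylation goes para to the methoxy group (the strongest director, this site is also ortho to fluorine), and the deactivated ketone does not react again.

Step 2
Reactants: 2 1-(5-bromo-2-fluoro-4-methoxyphenyl)ethan-1-one; 3 3-methoxyphenol
Product: 4 1-[5-bromo-4-methoxy-2-(3-methoxyphenoxy)phenyl]ethan-1-one
Conditions: K2CO3, DMF, 120 °C
Reagents that add atoms: none
Why: Nucleophilic aromatic substitution (SNAr) in which the fluoride, activated by the ortho acetyl group, is displaced by the phenoxide while the unactivated bromide stays.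

Step 3
Reactants: 4 1-[5-bromo-4-methoxy-2-(3-methoxyphenoxy)phenyl]ethan-1-one
Product: 5 2-[5-bromo-4-methoxy-2-(3-methoxyphenoxy)phenyl]-1-(morpholin-4-yl)ethane-1-thione
Conditions: S8, morpholine, 130 °C
Reagents that add atoms: sulfur, S1SSSSSSS1; morpholine, C1COCCN1
Why: Willgerodt–Kindler reaction moves the oxidised carbon of the aryl methyl ketone to the chain terminus and gives the arylthioacetmorpholide without touching the ethers or the aryl bromide.

Step 4
Reactants: 5 2-[5-bromo-4-methoxy-2-(3-methoxyphenoxy)phenyl]-1-(morpholin-4-yl)ethane-1-thione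
Product: 6 2-[5-bromo-4-methoxy-2-(3-methoxyphenoxy)phenyl]acetic acid
Conditions: KOH, EtOH/H2O, reflux; then aq HCl
Reagents that add atoms: potassium hydroxide, [K+].[OH-]; water, O
Why: Alkaline thioamide hydrolysis gives the arylacetic acid after acidification, and the diaryl ether, methyl ethers and aryl bromide are inert to hydroxide.

Step 5
Reactants: 6 2-[5-bromo-4-methoxy-2-(3-methoxyphenoxy)phenyl]acetic acid
Product: 7 2-bromo-3,7-dimethoxydibenzo[b,f]oxepin-10(11H)-one
Conditions: P2O5–MeSO3H (1:10 w/w), 50 °C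
Reagents that add atoms: none
Why: Intramolecular Friedel–Crafts acylation closes the seven-membered ring on ring B ortho to the ether oxygen and para to the methoxy group, the only activated and unhindered position the tether can reach.

Step 6
Reactants: 7 2-bromo-3,7-dimethoxydibenzo[b,f]oxepin-10(11H)-one
Product: 8 2-bromo-3,7-dihydroxydibenzo[b,f]oxepin-10(11H)-one
Conditions: BBr3, CH2Cl2, −78 °C → rt; then H2O
Reagents that add atoms: none
Why: Lewis-acid ether cleavage removes both methyl groups now, before the acid-sensitive prenyl groups and enol ether exist, while the diaryl ether, ketone and aryl bromide survive.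

Step 7
Reactants: 8 2-bromo-3,7-dihydroxydibenzo[b,f]oxepin-10(11H)-one
Product: 9 2-bromo-3,7-bis(triisopropylsilyloxy)dibenzo[b,f]oxepin-10(11H)-one
Conditions: TIPSCl, imidazole, DMF, rt
Reagents that add atoms: chlorotriisopropylsilane, CC(C)[Si](Cl)(C(C)C)C(C)C
Why: Silylation of both phenols gives bulky aryl silyl ethers that tolerate enolate, mesylation and mild acid chemistry and are removed by fluoride at the end.

Step 8
Reactants: 9 2-bromo-3,7-bis(triisopropylsilyloxy)dibenzo[b,f]oxepin-10(11H)-one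
Product: 10 2-(3-methylbut-2-en-1-yl)-3,7-bis(triisopropylsilyloxy)dibenzo[b,f]oxepin-10(11H)-one
Conditions: Pd(PPh3)4 (10 mol %), Bu3SnCH2CH=CMe2, DMF, 100 °C
Reagents that add atoms: tributyl(3-methylbut-2-en-1-yl)stannane, CCCC[Sn](CCCC)(CCCC)CC=C(C)C
Why: Stille cross-coupling of the aryl bromide with the prenylstannane gives the linear prenyl arene under neutral conditions that leave the enolisable ketone and silyl ethers alone.

**Fragment 2: the aldehyde**

Step 9
Reactants: 11 nerol, (2Z)-3,7-dimethylocta-2,6-dien-1-ol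
Product: 12 [(2S,3R)-3-methyl-3-(4-methylpent-3-en-1-yl)oxiran-2-yl]methanol
Conditions: Ti(OiPr)4 (10 mol %), L-(+)-diethyl tartrate (12 mol %), t-BuOOH, 4 Å MS, CH2Cl2, −20 °C
Reagents that add atoms: tert-butyl hydroperoxide, CC(C)(C)OO
Why: Sharpless asymmetric epoxidation, in which the Ti(OiPr)4/L-(+)-diethyl tartrate catalyst epoxidises only the allylic-alcohol double bond of the Z-alkene on the face that gives the (2S,3R)-epoxide, leaving the distal alkene untouched.

Step 10
Reactants: 12 [(2S,3R)-3-methyl-3-(4-methylpent-3-en-1-yl)oxiran-2-yl]methanol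
Product: 13 (2S,3S)-3,7-dimethyloct-6-ene-1,2,3-triol
Conditions: HClO4 (3% aq, cat.), THF/H2O, 0 °C
Reagents that add atoms: water, O
Why: Acid-catalysed epoxide hydrolysis in which water attacks the tertiary carbon C3 with inversion while C2 keeps its configuration, giving the (2S,3S)-triol whose C3 becomes pyran C2 (S) and whose C2 becomes pyran C3 (S).

Step 11
Reactants: 13 (2S,3S)-3,7-dimethyloct-6-ene-1,2,3-triol
Product: 14 (2S,3S)-1,2-bis[(tert-butyldimethylsilyl)oxy]-3,7-dimethyloct-6-en-3-ol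
Conditions: TBSCl, imidazole, DMAP (cat.), DMF, rt → 40 °C
Reagents that add atoms: tert-butylchlorodimethylsilane, CC(C)(C)[Si](C)(C)Cl
Why: Silylation with TBSCl/imidazole takes the primary and secondary hydroxyls but never the tertiary one.

Step 12
Reactants: 14 (2S,3S)-1,2-bis[(tert-butyldimethylsilyl)oxy]-3,7-dimethyloct-6-en-3-ol
Product: 15 (2S,3S)-2-[(tert-butyldimethylsilyl)oxy]-3,7-dimethyloct-6-ene-1,3-diol
Conditions: HF·pyridine, pyridine, THF, 0 °C
Reagents that add atoms: none
Why: Selective desilylation in which buffered HF·pyridine cleaves the unhindered primary silyl ether much faster than the secondary one next to the quaternary carbon.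

Step 13
Reactants: 15 (2S,3S)-2-[(tert-butyldimethylsilyl)oxy]-3,7-dimethyloct-6-ene-1,3-diol
Product: 16 (2R,3S)-2-[(tert-butyldimethylsilyl)oxy]-3-hydroxy-3,7-dimethyloct-6-enal
Conditions: Dess–Martin periodinane, CH2Cl2, 0 °C → rt
Reagents that add atoms: none
Why: Dess–Martin oxidation converts the primary alcohol to the aldehyde under non-basic conditions that do not epimerise the α-silyloxy centre (the descriptor changes from S to R only through priority change), and the tertiary alcohol cannot be oxidised.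

Step 14
Reactants: 16 (2R,3S)-2-[(tert-butyldimethylsilyl)oxy]-3-hydroxy-3,7-dimethyloct-6-enal
Product: 17 (2R,3S)-2-[(tert-butyldimethylsilyl)oxy]-3,7-dimethyl-3-[(trimethylsilyl)oxy]oct-6-enal
Conditions: 1-(trimethylsilyl)imidazole, CH2Cl2, rt
Reagents that add atoms: 1-(trimethylsilyl)imidazole, C[Si](C)(C)n1ccnc1
Why: Neutral silylation caps the tertiary alcohol as a labile TMS ether so that no free hydroxyl interferes with the enolate or the mesylation.

**Union and endgame**

Step 15
Reactants: 10 2-(3-methylbut-2-en-1-yl)-3,7-bis(triisopropylsilyloxy)dibenzo[b,f]oxepin-10(11H)-one; 17 (2R,3S)-2-[(tert-butyldimethylsilyl)oxy]-3,7-dimethyl-3-[(trimethylsilyl)oxy]oct-6-enal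
Product: 19 11-{(2S,3S)-2-[(tert-butyldimethylsilyl)oxy]-1-hydroxy-3,7-dimethyl-3-[(trimethylsilyl)oxy]oct-6-en-1-yl}-2-(3-methylbut-2-en-1-yl)-3,7-bis(triisopropylsilyloxy)dibenzo[b,f]oxepin-10(11H)-one (diastereomer mixture at C11/C1′), via lithium enolate 18 (not isolated)
Conditions: LiN(SiMe3)2 (1.0 equiv), THF, −78 °C; then 17, −78 °C; AcOH quench at −78 °C
Reagents that add atoms: none
Why: Intermolecular aldol addition in which the stabilised lithium enolate of the only enolisable position (C11) adds to the aldehyde faster than it deprotonates it, forming the C11–C1′ bond; the two new stereocentres are removed later and the (2′S,3′S) centres are untouched.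

Step 16
Reactants: 19 aldol adduct
Product: 21 11-{(2S,3S)-2-[(tert-butyldimethylsilyl)oxy]-3,7-dimethyl-3-[(trimethylsilyl)oxy]oct-6-en-1-ylidene}-2-(3-methylbut-2-en-1-yl)-3,7-bis(triisopropylsilyloxy)dibenzo[b,f]oxepin-10(11H)-one (E/Z mixture), via mesylate 20 (not isolated)
Conditions: MsCl, Et3N, CH2Cl2, 0 °C → rt
Reagents that add atoms: none
Why: Mesylation of the only free hydroxyl followed by E1cB elimination through the acidic α-aryl ketone proton completes the aldol condensation to the conjugated enone.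

Step 17
Reactants: 21 enone
Product: 22 11-{(2S,3S)-2-[(tert-butyldimethylsilyl)oxy]-3,7-dimethyl-3-[(trimethylsilyl)oxy]oct-6-en-1-yl}-2-(3-methylbut-2-en-1-yl)-3,7-bis(triisopropylsilyloxy)dibenzo[b,f]oxepin-10(11H)-one (epimer mixture at C11)
Conditions: [(Ph3P)CuH]6 (0.5 equiv), toluene, H2O (5 equiv), rt
Reagents that add atoms: none
Why: Copper hydride conjugate reduction (Stryker reduction) delivers hydride only to the β-carbon of the enone, leaving the ketone, the isolated trisubstituted alkenes and the silyl ethers intact.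

Step 18
Reactants: 22 saturated ketone
Product: 25 (2S,3S)-3-[(tert-butyldimethylsilyl)oxy]-2-methyl-2-(4-methylpent-3-en-1-yl)-3,4-dihydro-2H-pyran fused at C10=C11 of dibenzo[b,f]oxepine (O1 on C10; C4 on C11) carrying 3-methylbut-2-en-1-yl at C2 plus TIPS ethers at C3 and C7 of the oxepine, via hydroxy ketone 23 (not isolated), via cyclic hemiketal 24 (not isolated)
Conditions: PPTS (cat.), MeOH/CH2Cl2, rt; then PPTS (cat.), 4 Å MS, toluene, 90 °C
Reagents that add atoms: none
Why: Acid-catalysed methanolysis of the tertiary TMS ether followed by cyclodehydration of the δ-hydroxy ketone (hemiketalisation then loss of water) gives the six-membered enol ether conjugated with both arenes; no C–O bond at either stereocentre is broken, so (2S,3S) is retained, and the TBS group keeps the secondary oxygen from closing a five-membered ring.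

Step 19
Reactants: 25 silyl-protected tetracycle
Product: 26 target, (2S,3S)-3-hydroxy-2-methyl-2-(4-methylpent-3-en-1-yl)-3,4-dihydro-2H-pyran fused at C10=C11 of dibenzo[b,f]oxepine (O1 on C10; C4 on C11) with OH at oxepine C3 and C7 and 3-methylbut-2-en-1-yl at oxepine C2
Conditions: Bu4NF (5 equiv), AcOH (5 equiv), THF, rt → 45 °C
Reagents that add atoms: none
Why: Fluoride-mediated desilylation removes the two aryl TIPS ethers and the secondary TBS ether under buffered, non-acidic conditions that harm neither the enol ether nor the prenyl groups.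

**Compound list**
1 | 2-bromo-5-fluoroanisole | COc1cc(F)ccc1Br | starting material
2 | 1-(5-bromo-2-fluoro-4-methoxyphenyl)ethan-1-one | CC(=O)c1cc(Br)c(OC)cc1F | intermediate
3 | 3-methoxyphenol | COc1cccc(O)c1 | starting material
4 | 1-[5-bromo-4-methoxy-2-(3-methoxyphenoxy)phenyl]ethan-1-one | CC(=O)c1cc(Br)c(OC)cc1Oc1cccc(OC)c1 | intermediate
5 | 2-[5-bromo-4-methoxy-2-(3-methoxyphenoxy)phenyl]-1-(morpholin-4-yl)ethane-1-thione | S=C(Cc1cc(Br)c(OC)cc1Oc1cccc(OC)c1)N1CCOCC1 | intermediate
6 | 2-[5-bromo-4-methoxy-2-(3-methoxyphenoxy)phenyl]acetic acid | OC(=O)Cc1cc(Br)c(OC)cc1Oc1cccc(OC)c1 | intermediate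
7 | 2-bromo-3,7-dimethoxydibenzo[b,f]oxepin-10(11H)-one | O=C1Cc2cc(Br)c(OC)cc2Oc2cc(OC)ccc12 | intermediate
8 | 2-bromo-3,7-dihydroxydibenzo[b,f]oxepin-10(11H)-one | O=C1Cc2cc(Br)c(O)cc2Oc2cc(O)ccc12 | intermediate
9 | 2-bromo-3,7-bis(triisopropylsilyloxy)dibenzo[b,f]oxepin-10(11H)-one | O=C1Cc2cc(Br)c(O[Si](C(C)C)(C(C)C)C(C)C)cc2Oc2cc(O[Si](C(C)C)(C(C)C)C(C)C)ccc12 | intermediate
10 | 2-(3-methylbut-2-en-1-yl)-3,7-bis(triisopropylsilyloxy)dibenzo[b,f]oxepin-10(11H)-one | O=C1Cc2cc(CC=C(C)C)c(O[Si](C(C)C)(C(C)C)C(C)C)cc2Oc2cc(O[Si](C(C)C)(C(C)C)C(C)C)ccc12 | intermediate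
11 | nerol, (2Z)-3,7-dimethylocta-2,6-dien-1-ol | CC(C)=CCC/C(C)=C\CO | starting material
12 | [(2S,3R)-3-methyl-3-(4-methylpent-3-en-1-yl)oxiran-2-yl]methanol | CC(C)=CCC[C@@]1(C)O[C@H]1CO | intermediate
13 | (2S,3S)-3,7-dimethyloct-6-ene-1,2,3-triol | CC(C)=CCC[C@](C)(O)[C@@H](O)CO | intermediate
14 | (2S,3S)-1,2-bis[(tert-butyldimethylsilyl)oxy]-3,7-dimethyloct-6-en-3-ol | CC(C)=CCC[C@](C)(O)[C@@H](O[Si](C)(C)C(C)(C)C)CO[Si](C)(C)C(C)(C)C | intermediate
15 | (2S,3S)-2-[(tert-butyldimethylsilyl)oxy]-3,7-dimethyloct-6-ene-1,3-diol | CC(C)=CCC[C@](C)(O)[C@@H](O[Si](C)(C)C(C)(C)C)CO | intermediate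
16 | (2R,3S)-2-[(tert-butyldimethylsilyl)oxy]-3-hydroxy-3,7-dimethyloct-6-enal | CC(C)=CCC[C@](C)(O)[C@@H](O[Si](C)(C)C(C)(C)C)C=O | intermediate
17 | (2R,3S)-2-[(tert-butyldimethylsilyl)oxy]-3,7-dimethyl-3-[(trimethylsilyl)oxy]oct-6-enal | CC(C)=CCC[C@](C)(O[Si](C)(C)C)[C@@H](O[Si](C)(C)C(C)(C)C)C=O | intermediate
18 | lithium enolate of 10 (lithium 2-(3-methylbut-2-en-1-yl)-3,7-bis(triisopropylsilyloxy)dibenzo[b,f]oxepin-10-olate) | [Li]OC1=Cc2cc(CC=C(C)C)c(O[Si](C(C)C)(C(C)C)C(C)C)cc2Oc2cc(O[Si](C(C)C)(C(C)C)C(C)C)ccc12 | intermediate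
19 | aldol adduct: 10 carrying at C11 the (2S,3S)-2-(TBS-oxy)-1-hydroxy-3,7-dimethyl-3-(TMS-oxy)oct-6-en-1-yl group (mixture at C11 and C1′) | CC(C)=CCC[C@](C)(O[Si](C)(C)C)[C@@H](O[Si](C)(C)C(C)(C)C)C(O)C1C(=O)c2ccc(O[Si](C(C)C)(C(C)C)C(C)C)cc2Oc2cc(O[Si](C(C)C)(C(C)C)C(C)C)c(CC=C(C)C)cc21 | intermediate
20 | C1′ methanesulfonate of 19 | CC(C)=CCC[C@](C)(O[Si](C)(C)C)[C@@H](O[Si](C)(C)C(C)(C)C)C(OS(C)(=O)=O)C1C(=O)c2ccc(O[Si](C(C)C)(C(C)C)C(C)C)cc2Oc2cc(O[Si](C(C)C)(C(C)C)C(C)C)c(CC=C(C)C)cc21 | intermediate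
21 | enone: 10 carrying at C11 the (2S,3S)-2-(TBS-oxy)-3,7-dimethyl-3-(TMS-oxy)oct-6-en-1-ylidene group (E/Z mixture) | CC(C)=CCC[C@](C)(O[Si](C)(C)C)[C@@H](O[Si](C)(C)C(C)(C)C)C=C1C(=O)c2ccc(O[Si](C(C)C)(C(C)C)C(C)C)cc2Oc2cc(O[Si](C(C)C)(C(C)C)C(C)C)c(CC=C(C)C)cc21 | intermediate
22 | saturated ketone: 10 carrying at C11 the (2S,3S)-2-(TBS-oxy)-3,7-dimethyl-3-(TMS-oxy)oct-6-en-1-yl group (epimers at C11) | CC(C)=CCC[C@](C)(O[Si](C)(C)C)[C@@H](O[Si](C)(C)C(C)(C)C)CC1C(=O)c2ccc(O[Si](C(C)C)(C(C)C)C(C)C)cc2Oc2cc(O[Si](C(C)C)(C(C)C)C(C)C)c(CC=C(C)C)cc21 | intermediate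
23 | hydroxy ketone: 22 with free tertiary 3′-OH, (2′S,3′S) | CC(C)=CCC[C@](C)(O)[C@@H](O[Si](C)(C)C(C)(C)C)CC1C(=O)c2ccc(O[Si](C(C)C)(C(C)C)C(C)C)cc2Oc2cc(O[Si](C(C)C)(C(C)C)C(C)C)c(CC=C(C)C)cc21 | intermediate
24 | cyclic hemiketal: (2S,3S)-tetrahydropyran fused at C10–C11 of the 10,11-dihydro-oxepine, OH on the ketal carbon C10, otherwise as 25 | CC(C)=CCC[C@]1(C)OC2(O)C(C[C@@H]1O[Si](C)(C)C(C)(C)C)c1cc(CC=C(C)C)c(O[Si](C(C)C)(C(C)C)C(C)C)cc1Oc1cc(O[Si](C(C)C)(C(C)C)C(C)C)ccc12 | intermediate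
25 | (2S,3S)-3-O-TBS, oxepine 3,7-bis-O-TIPS ether of the target | CC(C)=CCC[C@]1(C)OC2=C(C[C@@H]1O[Si](C)(C)C(C)(C)C)c1cc(CC=C(C)C)c(O[Si](C(C)C)(C(C)C)C(C)C)cc1Oc1cc(O[Si](C(C)C)(C(C)C)C(C)C)ccc12 | intermediate
26 | CNP0185870.1, (2S,3S)-pyrano-fused 2-prenyl-dibenzo[b,f]oxepine-triol | CC(C)=CCC[C@]1(C)OC2=C(C[C@@H]1O)c1cc(CC=C(C)C)c(O)cc1Oc1cc(O)ccc12 | target

**Totals**
Total steps: 19. Longest linear sequence: 13 steps (steps 1–8, then 15–19); the nerol branch is 6 steps before the union.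

**Three steps most likely to fail**

Step 8 (Stille prenylation next to a bulky silyloxy group; slow coupling or some branched isomer). The fallback sets out from 9. Stille coupling with Bu3SnCH2CH=CH2 (Pd(PPh3)4, toluene, 100 °C), which has no regiochemical ambiguity, gives 2-(prop-2-en-1-yl)-3,7-bis(triisopropylsilyloxy)dibenzo[b,f]oxepin-10(11H)-one F1. Olefin cross-metathesis of F1 with excess 2-methylbut-2-ene (second-generation Grubbs catalyst RuCl2(=CHPh)(PCy3)(H2IMes), CH2Cl2, 40 °C) then comes back to the route at 10.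

Step 15 (aldol addition of a hindered, stabilised enolate to a hindered aldehyde; retro-aldol or silyl migration in the lithium aldolate). The fallback sets out from 10. Enol silylation (TMSOTf, Et3N, CH2Cl2, 0 °C) gives 2-(3-methylbut-2-en-1-yl)-3,7-bis(triisopropylsilyloxy)-10-(trimethylsilyloxy)dibenzo[b,f]oxepine F2. A Mukaiyama aldol addition of F2 to 17 (BF3·OEt2, CH2Cl2, −78 °C), which never forms a basic aldolate, comes back to the route at 19.

Step 18 (direct cyclodehydration of a tertiary alcohol onto a conjugated ketone may stall at the hemiketal or need acid strong enough to harm the prenyl groups). The fallback sets out from 22. Treatment with HC(OMe)3 and PPTS in MeOH at rt removes the TMS group and traps the ring-closed form as the isolable cyclic methyl ketal of 24 (OMe in place of the hemiketal OH) F3. Aprotic elimination of methanol from F3 with TMSOTf and iPr2NEt (CH2Cl2, −20 → 0 °C) through the oxocarbenium ion then comes back to the route at 25.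

Further compounds
F1 | step 8 | 2-(prop-2-en-1-yl)-3,7-bis(triisopropylsilyloxy)dibenzo[b,f]oxepin-10(11H)-one | O=C1Cc2cc(CC=C)c(O[Si](C(C)C)(C(C)C)C(C)C)cc2Oc2cc(O[Si](C(C)C)(C(C)C)C(C)C)ccc12
F2 | step 15 | 2-(3-methylbut-2-en-1-yl)-3,7-bis(triisopropylsilyloxy)-10-(trimethylsilyloxy)dibenzo[b,f]oxepine | C[Si](C)(C)OC1=Cc2cc(CC=C(C)C)c(O[Si](C(C)C)(C(C)C)C(C)C)cc2Oc2cc(O[Si](C(C)C)(C(C)C)C(C)C)ccc12
F3 | step 18 | cyclic methyl ketal of 24, (2S,3S) in the pyran ring, mixture at the ketal carbon and C11 | CC(C)=CCC[C@]1(C)OC2(OC)C(C[C@@H]1O[Si](C)(C)C(C)(C)C)c1cc(CC=C(C)C)c(O[Si](C(C)C)(C(C)C)C(C)C)cc1Oc1cc(O[Si](C(C)C)(C(C)C)C(C)C)ccc12
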